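## The problem

The target 18 is a three-carbon chain C7–C8–C9 held between two syringyl-type arenes: ring A (4-hydroxy-3,5-dimethoxyphenyl) is bonded through carbon to the ketone C7, and ring B (4-carboxy-2,6-dimethoxyphenyl) is bonded through its phenolic oxygen to C8, which also carries the hydroxymethyl carbon C9. No ring has to be closed, so the task is chain assembly: one aryl–carbonyl bond, one alkyl aryl ether bond and one C–C bond within the chain. C8 is the only stereocentre, it is (S), and nothing else in the molecule can relay chirality to it, so its configuration must come from a reagent, a catalyst or a removable auxiliary. In the target this centre is a C–H α to an aryl ketone and β to a free hydroxyl, so base would racemise it by enolisation or destroy it by loss of water or of formaldehyde; the ketone should therefore appear late and under non-basic conditions, and the last deprotection should be neutral. The ether oxygen of ring B is flanked by two methoxy groups, which makes the phenol a hindered, weak nucleophile: a displacement at the secondary carbon C8 by this phenol is the bond formation most likely to fail, whereas its alkylation by a primary α-halo ester is routine. The free phenol, carboxylic acid and primary alcohol must be masked during the organometallic steps, best by one kind of group that leaves in a single operation. The feature that opens the route is that C8 is a CH flanked by the acyl carbon C7, the aryloxy oxygen and the one-carbon arm C9: it is the α-carbon of an aryloxyacetic acid derivative, whose enolate can take up C9 as a formaldehyde cation equivalent under the control of an auxiliary on C7.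

## Retrosynthesis

**18 to 17.** The three O–benzyl bonds (ester on ring B, aryl ether on ring A, alkyl ether on C9) are cut last. Benzyl is chosen for all three because hydrogenolysis is neutral. Silyl, acetal or tert-butyl groups would need acid or fluoride at the stage of the β-hydroxy ketone. The forward step only asks that the aryl ketone and the C8–O bond outlast the O–benzyl bonds under hydrogen.

**17 to 12 and 16.** The ring A–C7 bond is cut to the S-ethyl thioester 12 and the arylzinc chloride 16. Reagent 16 comes from bromide 14 through the arylmagnesium bromide 15, and 14 is one benzylation away from the commercial bromophenol 13. The neighbouring polar cut, an N-methoxy-N-methylamide attacked by the arylmagnesium reagent 15, was weighed and set aside. It would expose the benzyl ester of ring B first to an aluminium amide and then to a hard carbon nucleophile. The thioester–organozinc pair is coupled under palladium catalysis without base, so neither the ester nor the C8–H is at risk. This cut removes ring A completely from the chiral fragment.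

**12 to 11.** The C7–S bond is traced back to the C7–N bond of imide 11. Thiolate cleavage of an N-acyl oxazolidinone gives the thioester in one step and returns the auxiliary 6. Passing through the acid would add a step and an activation that could epimerise C8. The forward reaction must attack the exocyclic carbonyl only.

**11 to 8 and 9.** The C8–C9 bond is cut to the aryloxyacetyl imide 8 and benzyl chloromethyl ether 9. This is the only cut within the chain that creates the stereocentre while making a C–C bond. A cut at C8–O would require the hindered ring B phenol to displace at a secondary centre, and a cut at C7–C8 would require an acyl anion. Precursor 8 has no stereocentre in the chain and carries all of ring B. The forward step asks for a single enolate geometry and one open face, and delivers C9 already protected as the benzyl ether needed for the endgame. A minor diastereomer can be removed at this stage because the auxiliary is still attached.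

**8 to 5 and 6.** The C7–N bond is cut to the aryloxyacetic acid 5 and (R)-4-benzyloxazolidin-2-one 6, joined through the mixed anhydride 7. Acid 5 is achiral, so the acylation has no stereochemical demand.

**5 to 4, then to 2 and 3.** The O–CH2 bond of the ether is cut to benzyl syringate 2 and tert-butyl bromoacetate 3. The ether is thus made at a primary carbon before any stereocentre exists. The tert-butyl ester of 4 is cleaved by acid in the presence of the benzyl ester.

**2 to 1.** The benzyl ester is traced back to syringic acid 1, which supplies ring B with all its oxygen substituents in place.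

## Roads not taken

**Alternative 1:** No skeletal bond is made in the key step. The racemic α-aryloxy β-keto ester A1, with C9 at the ester oxidation level, would be reduced at C7 by RuCl(p-cymene)(TsDPEN) with a formate hydride source. C8 epimerises quickly between the two carbonyl groups, so one enantiomer is funnelled into the (1R,2R) hydroxy ester A2. The 2R centre of A2 has the spatial arrangement of the (S) centre of 18, and the descriptor changes when the ester becomes CH2OH.
- Merits: chirality is catalytic, no auxiliary is attached or removed, and A1 is assembled by simple enolate and phenoxide chemistry.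
- Weak points for this target: the C7 carbinol is made only to be oxidised back, so the route spends one reduction and one oxidation on a stereocentre that is absent from 18. The reoxidation must pick the benzylic alcohol in the presence of the new primary alcohol at C9. Once C7 is a ketone again, every stereoisomer of A2 with the wrong C8 configuration becomes the enantiomer of the target, so the final enantiopurity depends on both the enantio- and the diastereoselectivity of the reduction. The methoxymethyl and tert-butyl groups of A2 must finally leave under acid on a β-hydroxy ketone.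
- Comparison: this road is better in atom economy and avoids stoichiometric titanium. The chosen plan sets against this that C8 is made directly at the final oxidation pattern, that the wrong isomer is a separable diastereomer, and that the last step is neutral.

**Alternative 2:** The C7–C8 bond is cut. A thiamine-dependent benzaldehyde lyase would use aldehyde A3 as acyl donor and aldehyde A4 as acceptor and give the (R)-acyloin A5. A5 has a hydroxyl where the target has the aryloxy group, and the opposite spatial arrangement. A Mitsunobu reaction with phenol 2, with inversion, would be needed to reach 17.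
- Merits: this is the shortest road, about half the length of the chosen one. The C–C bond and the stereocentre come from two simple aldehydes in one catalytic, aqueous step.
- Weak points for this target: the donor A3 is bulky and sparingly water-soluble, and it is uncertain that the enzyme accepts it. More seriously, the ether bond would have to be made by SN2 displacement at a carbinol carbon α to an aryl ketone, by a phenol with two ortho substituents. Enolisation of the activated ketol, and hence racemisation, competes with a slow substitution, and the enolisable ketone is present from the first step on.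
- Comparison: in step count this road is clearly better. The chosen plan sets against this that the ether bond is formed on a primary carbon before the stereocentre exists, and that C8 never has to undergo substitution.

**Alternative 3:** The ring A–C7 bond is cut. The S-ethyl thioester A6 and the boronic acid A7 would be coupled under Pd2(dba)3, tri(2-furyl)phosphine and Cu(O2C-C4H3S) (copper thiophene-2-carboxylate) to give ketone A8. The stereocentre of A6 would be bought from the chiral pool as a glyceric acid derivative.
- Merits: the coupling is neutral and base-free and tolerates esters. No auxiliary is needed, and the tert-butyl ester, methoxymethyl ether and silyl ether of A8 can all leave in one acidic step.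
- Weak points for this target: A6 still requires the C8–O bond to be made by an inverting displacement of a secondary glycerate hydroxyl with the hindered ring B phenol, the same doubtful bond formation as in alternative 2, though at a less enolisable ester. The acid-labile ester and alkoxy centre must then be carried to the thioester without epimerisation. The final deprotection exposes the β-hydroxy ketone to acid.
- Comparison: the chosen plan uses the same logic of a thioester as a neutral acyl donor for the ring A–C7 bond, with an organozinc in place of the boronic acid and copper carboxylate. In that respect the two roads are equal, and this road is better in avoiding the auxiliary and its two extra steps. The chosen plan sets against this a stereocentre made by C–C bond formation with predictable facial control, purification at the diastereomer stage, and a neutral final hydrogenolysis.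

Key step: step 5

Assumption: the (S) descriptor at C8 is read from the target SMILES with the priority order aryloxy oxygen, C7, C9, H; this order is unchanged in 11, 12 and 17, so the descriptor is (S) throughout.

## Route

Step 1
Reactants: 1 syringic acid (4-hydroxy-3,5-dimethoxybenzoic acid)
Product: 2 benzyl 4-hydroxy-3,5-dimethoxybenzoate
Conditions: BnBr, KHCO3, DMF, 40 °C
Reagents that add atoms: benzyl bromide, BrCc1ccccc1
Why: Chemoselective SN2 alkylation of the carboxylate: hydrogencarbonate deprotonates only the carboxylic acid, so the less acidic, hindered phenol stays free.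

Step 2
Reactants: 2 benzyl 4-hydroxy-3,5-dimethoxybenzoate, 3 tert-butyl bromoacetate
Product: 4 benzyl 4-(2-tert-butoxy-2-oxoethoxy)-3,5-dimethoxybenzoate
Conditions: K2CO3, DMF, 50 °C
Reagents that add atoms: none
Why: Williamson ether synthesis; the phenoxide is hindered, but an α-bromo ester is a very reactive primary SN2 electrophile, so the ring B ether bond is made before any stereocentre exists.

Step 3
Reactants: 4 benzyl 4-(2-tert-butoxy-2-oxoethoxy)-3,5-dimethoxybenzoate
Product: 5 2-{4-[(benzyloxy)carbonyl]-2,6-dimethoxyphenoxy}acetic acid
Conditions: CF3CO2H–CH2Cl2 (1:3), 0 °C → rt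
Reagents that add atoms: none
Why: Acidolysis of the tert-butyl ester with loss of 2-methylpropene; the benzyl ester and the aryl methyl ethers are stable to trifluoroacetic acid at room temperature.

Step 4
Reactants: 5 2-{4-[(benzyloxy)carbonyl]-2,6-dimethoxyphenoxy}acetic acid, 6 (R)-4-benzyloxazolidin-2-one
Product: 8 benzyl 4-{2-[(R)-4-benzyl-2-oxooxazolidin-3-yl]-2-oxoethoxy}-3,5-dimethoxybenzoate, via mixed pivalic anhydride 7 (not isolated)
Conditions: t-BuCOCl, Et3N, THF, −20 °C; then 6, LiCl, −20 °C → rt
Reagents that add atoms: pivaloyl chloride, CC(C)(C)C(=O)Cl (its acyl group appears in intermediate 7 only)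
Why: N-acylation of the oxazolidinone through a mixed anhydride, activated by LiCl and Et3N; the nucleophile attacks the less hindered aryloxyacetyl carbonyl, and the mild amine base spares the benzyl ester.

Step 5
Reactants: 8 benzyl 4-{2-[(R)-4-benzyl-2-oxooxazolidin-3-yl]-2-oxoethoxy}-3,5-dimethoxybenzoate, 9 benzyl chloromethyl ether
Product: 11 benzyl 4-{[(S)-1-[(R)-4-benzyl-2-oxooxazolidin-3-yl]-3-(benzyloxy)-1-oxopropan-2-yl]oxy}-3,5-dimethoxybenzoate, via chlorotitanium Z-enolate 10 (not isolated)
Conditions: TiCl4 (1.1 equiv), CH2Cl2, 0 °C; iPr2NEt (1.15 equiv), 0 °C; then 9 (2 equiv), 0 °C; aq. NH4Cl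
Reagents that add atoms: TiCl4, Cl[Ti](Cl)(Cl)Cl (its atoms appear in intermediate 10 only)
Why: TiCl4 binds both imide carbonyl groups and iPr2NEt removes a C8 proton (soft enolisation) to give the Z-enolate 10, with the aryloxy group cis to the enolate oxygen so that allylic strain with the oxazolidinone is avoided. Tetravalent titanium bridges the enolate oxygen and the ring carbonyl, which fixes the auxiliary so that its (R)-benzyl group covers one face of C8. Ether 9 is ionised by the Lewis acid to the benzyloxymethyl oxocarbenium ion, which adds to the open face and forms the C8–C9 bond. The closest known reaction type is the titanium enolate alkylation of N-acyl oxazolidinones with chloromethyl ethers, together with the alkylation of α-alkoxyacetyl imides. No ring is closed. The new stereocentre C8 is controlled by the auxiliary: attack anti to the benzyl group of the (R)-oxazolidinone on the chelated Z-enolate gives (S), since the aryloxy oxygen outranks the acyl carbon, which outranks CH2OBn. Only facial selectivity is needed because the enolate geometry is fixed, and the chelate secures it: the aryloxy oxygen is an aryl ether crowded by two ortho methoxy groups and a poor competing ligand. A minor diastereomer is separable at this stage, and the benzyl ester and methyl ethers tolerate TiCl4 at 0 °C.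

Step 6
Reactants: 11 benzyl 4-{[(S)-1-[(R)-4-benzyl-2-oxooxazolidin-3-yl]-3-(benzyloxy)-1-oxopropan-2-yl]oxy}-3,5-dimethoxybenzoate
Product: 12 benzyl 4-{[(S)-3-(benzyloxy)-1-(ethylsulfanyl)-1-oxopropan-2-yl]oxy}-3,5-dimethoxybenzoate
Conditions: EtSH (3 equiv), n-BuLi (2 equiv), THF, 0 °C; aq. NH4Cl
Reagents that add atoms: ethanethiol, CCS (delivered as lithium ethanethiolate, [Li+].[S-]CC)
Why: Thiolysis of the N-acyl oxazolidinone: the small, soft thiolate attacks the exocyclic carbonyl and expels the oxazolidinone anion, which returns auxiliary 6. The benzyl ester is not exchanged because an alkoxide is a far poorer leaving group, and the weakly basic thiolate should not epimerise C8.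

Step 7
Reactants: 13 4-bromo-2,6-dimethoxyphenol
Product: 14 2-(benzyloxy)-5-bromo-1,3-dimethoxybenzene
Conditions: BnBr, K2CO3, DMF, 50 °C
Reagents that add atoms: benzyl bromide, BrCc1ccccc1
Why: Williamson benzylation of the phenol; the benzyl ether masks the ring A phenol through the organometallic step and leaves with the other benzyl groups at the end.

Step 8
Reactants: 12 benzyl 4-{[(S)-3-(benzyloxy)-1-(ethylsulfanyl)-1-oxopropan-2-yl]oxy}-3,5-dimethoxybenzoate, 14 2-(benzyloxy)-5-bromo-1,3-dimethoxybenzene
Product: 17 benzyl 4-{[(S)-3-(benzyloxy)-1-[4-(benzyloxy)-3,5-dimethoxyphenyl]-1-oxopropan-2-yl]oxy}-3,5-dimethoxybenzoate, via arylmagnesium bromide 15 (not isolated), via arylzinc chloride 16 (not isolated)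
Conditions: 14, Mg, THF, reflux; ZnCl2 (slight excess), THF, 0 °C → rt; then 12, PdCl2(PPh3)2 (5 mol%), THF–toluene, rt; aq. NH4Cl
Reagents that add atoms: magnesium, [Mg], and ZnCl2, Cl[Zn]Cl (their atoms appear in intermediates 15 and 16 only)
Why: Fukuyama coupling: zerovalent palladium, formed in the flask from PdCl2(PPh3)2 and the organozinc, inserts into the C(O)–S bond, and transmetalation with 16 and reductive elimination give the ketone. Arylzinc halides do not add to the benzyl ester or to the product ketone and are too weakly basic to enolise C8, so the (S) centre is carried over unchanged.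

Step 9
Reactants: 17 benzyl 4-{[(S)-3-(benzyloxy)-1-[4-(benzyloxy)-3,5-dimethoxyphenyl]-1-oxopropan-2-yl]oxy}-3,5-dimethoxybenzoate
Product: 18 4-{[(S)-3-hydroxy-1-(4-hydroxy-3,5-dimethoxyphenyl)-1-oxopropan-2-yl]oxy}-3,5-dimethoxybenzoic acid
Conditions: H2 (1 atm), Pd/C (10% palladium on carbon), EtOAc, rt
Reagents that add atoms: none
Why: Catalytic hydrogenolysis of the benzyl ester, the aryl benzyl ether and the alkyl benzyl ether under neutral conditions. The electron-rich, para-oxygenated aryl ketone is reduced much more slowly than O–benzyl bonds are cleaved, and neutrality protects the enolisable, β-hydroxylated C8 centre.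

## Compound list

1 | syringic acid (4-hydroxy-3,5-dimethoxybenzoic acid) | COc1cc(C(=O)O)cc(OC)c1O | starting material
2 | benzyl 4-hydroxy-3,5-dimethoxybenzoate | COc1cc(C(=O)OCc2ccccc2)cc(OC)c1O | intermediate
3 | tert-butyl bromoacetate | CC(C)(C)OC(=O)CBr | starting material
4 | benzyl 4-(2-tert-butoxy-2-oxoethoxy)-3,5-dimethoxybenzoate | COc1cc(C(=O)OCc2ccccc2)cc(OC)c1OCC(=O)OC(C)(C)C | intermediate
5 | 2-{4-[(benzyloxy)carbonyl]-2,6-dimethoxyphenoxy}acetic acid | COc1cc(C(=O)OCc2ccccc2)cc(OC)c1OCC(=O)O | intermediate
6 | (R)-4-benzyloxazolidin-2-one | O=C1N[C@H](Cc2ccccc2)CO1 | starting material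
7 | 2-{4-[(benzyloxy)carbonyl]-2,6-dimethoxyphenoxy}acetic pivalic anhydride | COc1cc(C(=O)OCc2ccccc2)cc(OC)c1OCC(=O)OC(=O)C(C)(C)C | intermediate
8 | benzyl 4-{2-[(R)-4-benzyl-2-oxooxazolidin-3-yl]-2-oxoethoxy}-3,5-dimethoxybenzoate | O=C1OC[C@@H](Cc2ccccc2)N1C(=O)COc1c(OC)cc(C(=O)OCc2ccccc2)cc1OC | intermediate
9 | benzyl chloromethyl ether | ClCOCc1ccccc1 | starting material
10 | trichlorotitanium (Z)-enolate of 8, benzyl 4-{[(Z)-2-[(R)-4-benzyl-2-oxooxazolidin-3-yl]-2-(trichlorotitanyloxy)ethenyl]oxy}-3,5-dimethoxybenzoate | O=C1OC[C@@H](Cc2ccccc2)N1/C(O[Ti](Cl)(Cl)Cl)=C/Oc1c(OC)cc(C(=O)OCc2ccccc2)cc1OC | intermediate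
11 | benzyl 4-{[(S)-1-[(R)-4-benzyl-2-oxooxazolidin-3-yl]-3-(benzyloxy)-1-oxopropan-2-yl]oxy}-3,5-dimethoxybenzoate | O=C1OC[C@@H](Cc2ccccc2)N1C(=O)[C@H](COCc2ccccc2)Oc1c(OC)cc(C(=O)OCc2ccccc2)cc1OC | intermediate
12 | benzyl 4-{[(S)-3-(benzyloxy)-1-(ethylsulfanyl)-1-oxopropan-2-yl]oxy}-3,5-dimethoxybenzoate | CCSC(=O)[C@H](COCc1ccccc1)Oc1c(OC)cc(C(=O)OCc2ccccc2)cc1OC | intermediate
13 | 4-bromo-2,6-dimethoxyphenol | COc1cc(Br)cc(OC)c1O | starting material
14 | 2-(benzyloxy)-5-bromo-1,3-dimethoxybenzene | COc1cc(Br)cc(OC)c1OCc1ccccc1 | intermediate
15 | [4-(benzyloxy)-3,5-dimethoxyphenyl]magnesium bromide | COc1cc([Mg]Br)cc(OC)c1OCc1ccccc1 | intermediate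
16 | [4-(benzyloxy)-3,5-dimethoxyphenyl]zinc chloride | COc1cc([Zn]Cl)cc(OC)c1OCc1ccccc1 | intermediate
17 | benzyl 4-{[(S)-3-(benzyloxy)-1-[4-(benzyloxy)-3,5-dimethoxyphenyl]-1-oxopropan-2-yl]oxy}-3,5-dimethoxybenzoate | COc1cc(C(=O)[C@H](COCc2ccccc2)Oc2c(OC)cc(C(=O)OCc3ccccc3)cc2OC)cc(OC)c1OCc1ccccc1 | intermediate
18 | 4-{[(S)-3-hydroxy-1-(4-hydroxy-3,5-dimethoxyphenyl)-1-oxopropan-2-yl]oxy}-3,5-dimethoxybenzoic acid | COc1cc(C(=O)[C@H](CO)Oc2c(OC)cc(C(=O)O)cc2OC)cc(OC)c1O | target

## Step count and least certain steps

Total step count: 9. Longest linear sequence: 8 steps (steps 1 to 6, 8 and 9, from syringic acid 1); step 7 is a one-step branch.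

**Step 5 (key step).** Most likely to go wrong: incomplete enolisation or eroded facial selectivity. The Lewis acid may be shared out among the donor oxygens of ring B (two methoxy groups, the ether oxygen, the benzyl ester) instead of forming the imide chelate, and a non-chelated enolate would expose the other face.
Fallback, from 8 back to 11: the Lewis acid is left out altogether. Imide 8 is deprotonated with NaN(SiMe3)2 in THF at −78 °C to the sodium Z-enolate F1, in which sodium bridges the enolate oxygen and the ring carbonyl. F1 is alkylated by 9 in a direct SN2 displacement between −78 and −45 °C, the known alkali-metal alkylation of alkoxyacetyl imides. The open face is again the one opposite the benzyl group, so the product is 11.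

**Step 8.** Most likely to go wrong: slow transmetalation with homocoupling of the electron-rich arylzinc, or carry-over of arylmagnesium bromide that was not converted to the zinc reagent and then adds to the benzyl ester or the new ketone.
Fallback, from 12 and 14 back to 17: the organometallic is replaced by a boronic acid. Reagent 15 is made from 14 as in the route and quenched with B(OMe)3, and acidic work-up gives [4-(benzyloxy)-3,5-dimethoxyphenyl]boronic acid F3. F3 and 12 are joined by Liebeskind–Srogl coupling (Pd2(dba)3, tri(2-furyl)phosphine, Cu(O2C-C4H3S) (copper thiophene-2-carboxylate), THF, 50 °C), which needs no base and no carbanion and gives 17.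

**Step 6.** Most likely to go wrong: attack of the thiolate at the ring carbonyl with opening of the oxazolidinone, because the exocyclic carbonyl is shielded by a bulky α-carbon; or slow epimerisation at C8 if the thioester stays long in the thiolate solution.
Fallback, from 11 back to 12: the imide is hydrolysed with LiOH and H2O2 in THF–H2O at 0 °C, where hydroperoxide is known to choose the exocyclic carbonyl even of hindered imides. This gives (S)-3-(benzyloxy)-2-{4-[(benzyloxy)carbonyl]-2,6-dimethoxyphenoxy}propanoic acid F2 and auxiliary 6. F2 is then converted to 12 by Steglich thioesterification with ethanethiol (dicyclohexylcarbodiimide, catalytic 4-(dimethylamino)pyridine, CH2Cl2, 0 °C).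

**Step 9.** Most likely to go wrong: over-reduction of the aryl ketone to the benzylic alcohol, reductive cleavage of the carbonyl-activated C8–O bond, or stalling of the hydrogenolysis through sulfur traces from step 8.
Fallback, from 17 back to 18: the reductive cleavage is replaced by a Lewis-acid debenzylation with BCl3 and pentamethylbenzene as cation scavenger in CH2Cl2 at −78 °C, which removes benzyl ethers and benzyl esters without touching a ketone. It makes no new compound (F0).

## Further compounds

F1 | step 5 | sodium (Z)-enolate of 8, sodium (Z)-1-[(R)-4-benzyl-2-oxooxazolidin-3-yl]-2-{4-[(benzyloxy)carbonyl]-2,6-dimethoxyphenoxy}ethen-1-olate | O=C1OC[C@@H](Cc2ccccc2)N1/C([O-])=C/Oc1c(OC)cc(C(=O)OCc2ccccc2)cc1OC.[Na+]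
F2 | step 6 | (S)-3-(benzyloxy)-2-{4-[(benzyloxy)carbonyl]-2,6-dimethoxyphenoxy}propanoic acid | O=C(O)[C@H](COCc1ccccc1)Oc1c(OC)cc(C(=O)OCc2ccccc2)cc1OC
F3 | step 8 | [4-(benzyloxy)-3,5-dimethoxyphenyl]boronic acid | COc1cc(B(O)O)cc(OC)c1OCc1ccccc1
F0 | step 9 | none | none
A1 | alternative 1 | tert-butyl 4-({1-[3,5-dimethoxy-4-(methoxymethoxy)phenyl]-3-methoxy-1,3-dioxopropan-2-yl}oxy)-3,5-dimethoxybenzoate (racemic) | COCOc1c(OC)cc(C(=O)C(C(=O)OC)Oc2c(OC)cc(C(=O)OC(C)(C)C)cc2OC)cc1OC
A2 | alternative 1 | tert-butyl 4-{[(1R,2R)-1-[3,5-dimethoxy-4-(methoxymethoxy)phenyl]-1-hydroxy-3-methoxy-3-oxopropan-2-yl]oxy}-3,5-dimethoxybenzoate | COCOc1c(OC)cc([C@@H](O)[C@H](C(=O)OC)Oc2c(OC)cc(C(=O)OC(C)(C)C)cc2OC)cc1OC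
A3 | alternative 2 | 4-(benzyloxy)-3,5-dimethoxybenzaldehyde | COc1cc(C=O)cc(OC)c1OCc1ccccc1
A4 | alternative 2 | benzyloxyacetaldehyde | O=CCOCc1ccccc1
A5 | alternative 2 | (R)-3-(benzyloxy)-1-[4-(benzyloxy)-3,5-dimethoxyphenyl]-2-hydroxypropan-1-one | COc1cc(C(=O)[C@@H](COCc2ccccc2)O)cc(OC)c1OCc1ccccc1
A6 | alternative 3 | tert-butyl 4-{[(S)-3-(tert-butyldimethylsilyloxy)-1-(ethylsulfanyl)-1-oxopropan-2-yl]oxy}-3,5-dimethoxybenzoate | CCSC(=O)[C@H](CO[Si](C)(C)C(C)(C)C)Oc1c(OC)cc(C(=O)OC(C)(C)C)cc1OC
A7 | alternative 3 | [3,5-dimethoxy-4-(methoxymethoxy)phenyl]boronic acid | COCOc1c(OC)cc(B(O)O)cc1OC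
A8 | alternative 3 | tert-butyl 4-{[(S)-3-(tert-butyldimethylsilyloxy)-1-[3,5-dimethoxy-4-(methoxymethoxy)phenyl]-1-oxopropan-2-yl]oxy}-3,5-dimethoxybenzoate | COCOc1c(OC)cc(C(=O)[C@H](CO[Si](C)(C)C(C)(C)C)Oc2c(OC)cc(C(=O)OC(C)(C)C)cc2OC)cc1OC
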